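No rate constant is given, so the constants I reckon with have to be read from the readings of the earlier runs.

all flasks: substrate 0.10 M

|  | coupling partner | remark | time |
|---|---|---|---|
| north-west | 1.2 equiv | run made earlier |  |
| north | 2.7 equiv | run made earlier |  |
| flask | 1.80 equiv |  | 40 min |

| run | time / min | side product / % | target / % | substrate / % |
|---|---|---|---|---|
| north-west | 10.0 | 4.1 | 42.1 | 8.4 |
| north-west | 20.0 | 5.2 | 73.9 | 2.6 |
| north-west | 30.0 | 5.3 | 86.5 | 1.1 |
| north-west | 40.0 | 4.9 | 92.1 | 0 |
| north-west | 50.0 | 5.1 | 93.4 | 0 |
| north | 4.00 | 9.4 | 14.9 | 1.7 |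
| north | 12.0 | 17.5 | 54.0 | 0.7 |
| north | 20.0 | 18.7 | 70.1 | 0.2 |
| north | 30.0 | 19.4 | 77.7 | 0 |
| north | 50.0 | 19.6 | 80.0 | 0.4 |

(each reading ± 0.3 percentage points)



1. share of side product in side product plus target at 1.0 min
2. share of side product in side product plus target at 6.0 min
3. share of side product in side product plus target at 40 min

Where does the flask stop? Substrate is the limiting reagent against 1.80 equiv of coupling partner. In the north run the share of side product goes from 20.0% at 30.0 min to 19.7% at 50.0 min, so I treat the flask's share at 40 min as an end value.

How much goes aside? Let ρ be side product over target at the end, and replace the falling partner curve by its mean c̄, so that ρ = g·c̄, with c̄ = c₀(e − b) for a charge of e equivalents on substrate at c₀. Here g is a selectivity factor, ρ gained per mole per litre of mean partner. The last readings give ρ = 0.0546 in the north-west run and 0.245 in the north run, so I read g = 1.27 L mol⁻¹ and b = 0.770 equiv. For the flask c̄ = 0.103 M, so ρ = 0.131 and the share is 11.6%.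

Is the share that low throughout? In the north run it stands at 1.97 times its last reading at 4.00 min and 1.24 times it at 12.0 min. I therefore put the flask at 6.0 min between 14.4% and 22.7%, and at 1.0 min higher, without a number.

The forecast, noting “Target shows a lag”, gives 50%, 22% and 11.8%. The flask gives 42.3%, 22.7% and 11.3%.

    coupling partner + intermediate A → intermediate B (k = 0.489 L mol⁻¹ min⁻¹)
    intermediate C → target (k = 0.122 min⁻¹)
    intermediate A ⇌ intermediate C (K = 14.7, k = 0.432 min⁻¹)
    substrate + coupling partner ⇌ intermediate A (K = 151 L mol⁻¹, k = 7.55 L mol⁻¹ min⁻¹)
    intermediate B → side product (k = 0.642 min⁻¹)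

Through g, the flask's result corresponds to a mean partner of 0.100 M, against my 0.103 M. In the flask, half of the turnover from intermediate A to intermediate C is done by 2.65 min, and at 4.00 min side product stands at 5.14%, target at 13.3% and intermediate C at 47.4%. By 20.0 min intermediate C has fallen to 12.8%, target has reached 75.0% and side product 10.8%, against 11.1% at 40.0 min.

With 0.040 M of substrate and the same equivalents, taking b unchanged in equivalents, which no earlier run tested, g gives c̄ = 0.0412 M and a share of 4.97%. The computed share there is 5.50%.

(Readings and results stem from a simulated flask with made-up constants; scatter was added.)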